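The runs are simulated for substances that don't exist, and the scatter is random.

The pitfall in a cold flask is to carry speed from one temperature to another by the bench rule that a rate doubles every 10.0 K. The amber flask, at −20 °C, reads target up to 41.5% at 80.0 min and down to 36.8% at 150 min. The green run, the same charge at −35 °C, still rises at 300 min.

| flask | substrate | partner | temperature | remark | time |
|---|---|---|---|---|---|
| amber | 18 mM | 72 mM | −20 °C | the very flask that is asked about, followed so far |  |
| green | 18 mM | 72 mM | −35 °C | run made earlier |  |
| flask | 18 mM | 72.0 mM | −20 °C |  | 4.0 h |

| run | time / min | target / % |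
|---|---|---|
| amber | 30.0 | 26.0 |
| amber | 60.0 | 40.3 |
| amber | 80.0 | 41.5 |
| amber | 120 | 39.4 |
| amber | 150 | 36.8 |
| green | 60.0 | 5.2 |
| green | 120 | 14.9 |
| green | 180 | 24.1 |
| green | 240 | 30.5 |
| green | 300 | 34.6 |

(readings scatter by 0.3 percentage points)

- alder: at 4.0 h add partner, 50.0% of the amount charged, then wait 4.0 h
- birch: at 4.0 h raise the temperature by 25 K, then wait 4.0 h
- ash: change nothing and wait 4.0 h more
- elm: at 4.0 h take out 90% of the released group then present, then wait 4.0 h

- additions bring no volume worth counting

* target, in percent of the substrate first charged, at 4.0 h
* the option that brings most further target ("none" if no option brings more than 2 percentage points) (alder / birch / ash / elm / none)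
* target present, in percent of the substrate first charged, after alder
* target present, in percent of the substrate first charged, after elm

Applied honestly, the rule gives a factor 2.83 for the 15.0 K between the runs. But amber reads 26.0% at 30.0 min, and green passes that reading at about 198 min, so as read the same level of target takes a factor 6.59 longer there. That is more than the rule allows, by a ratio of 2.33, and here the rule stops working.

So I go to logarithms. My quantity is the decade width, read off these two runs as 18.3 K, the warming that buys one power of ten in speed; the rule's own width is 33.2 K. Carried above the temperatures of these runs, which makes it an estimate, the width turns the 25 K of birch into 1.37 decades, a factor 23.2, so its 4.0 h count as 92.7 h of amber time, longer than the amber run as read. The width says how far a flask travels, not which way, so I leave the sign of birch open and do not extend the amber fall to it.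

The forecast gives 31% (27% to 34%) now, 27% (19% to 36%) after alder and 35% (24% to 48%) after elm. It names elm as best and holds that “warming only speeds the loss”, where I keep the sign open.

The flask gives 31.9% at 4.0 h, 27.4% after alder and 27.4% after elm. The best option is birch, with 42 percentage points against −4.6 points for ash and −4.6 points for elm.

    substrate + partner → intermediate + released group (k = 0.0110 M⁻¹ s⁻¹, Ea = 60.0 kJ mol⁻¹)
    intermediate ⇌ target (K = 2.30, k = 7.40 × 10⁻⁴ s⁻¹, Ea = 68.0 kJ mol⁻¹, ΔH = 8.00 kJ mol⁻¹)
    intermediate ⇌ isomer of the product (K = 5.10, k = 3.20 × 10⁻⁴ s⁻¹, Ea = 72.0 kJ mol⁻¹, ΔH = −82.0 kJ mol⁻¹)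
    substrate ⇌ dormant form (K = 2.50, k = 4.10 × 10⁻⁵ s⁻¹, Ea = 77.0 kJ mol⁻¹, ΔH = 7.00 kJ mol⁻¹)
    (constants at −20 °C)

In the flask, substrate and partner gave intermediate and released group early, with 66% of that step's turnover up to 4.0 h done at 24.0 min. Then, with substrate at 0.869% at 120 min, target fell from 39.6% to 31.9% by 240 min while isomer of the product rose from 38.9% to 50.4%: kinetic against thermodynamic control. The relaxation half-life of intermediate and isomer of the product by this step alone is 30.2 min, and my estimate of 92.7 h of amber time for birch holds 184 of them.

The neighbour run at 5 °C throughout stands 25 K above the flask, so the width gives it the same estimated factor 23.2: its 4.0 h count as 92.7 h at −20 °C, longer than the 15 h of the other neighbour, and I expect it to keep less substrate than the 0.065% of that other neighbour. The neighbour at 5 °C ends with 0.0071% of its charged substrate, and with target at 73.6% against 26.8% in the 15 h neighbour.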